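What the impurity leaves of the enzyme is the number to carry through this flask. If one impurity molecule kills one enzyme molecule, the west flask keeps 0.110 µM of working enzyme: this is the surplus enzyme, enzyme charged minus impurity charged, and it is 11.0 % of the enzyme charge.

| flask | substrate | enzyme | impurity | remark | time |
|---|---|---|---|---|---|
| west | 0.010 M | 1 µM | 0.89 µM | the very flask that is asked about, followed so far |  |
| flask | 0.010 M | 1.0 µM | 0.89 µM |  | 30 h |

west run (percent of the substrate charged)

| time / h | target / % | substrate / % |
|---|---|---|
| 1.33 | 3.3 | 95.6 |
| 2.50 | 5.3 | 91.8 |
| 5.00 | 7.3 | 85.1 |
| 10.0 | 9.6 | 71.3 |
| 20.0 | 10.8 | 49.9 |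

(each reading ± 0.5 percentage points)

- additions bring no volume worth counting
- a reading or a percentage of target counts all its forms, free or not

- red: change nothing and wait 2.5 d more
- blue: at 30 h add enzyme, 100 % of the amount charged, then wait 2.5 d
- ochre: at 30 h add substrate, 50.0 % of the amount charged, then wait 2.5 d

1. target, in percent of the substrate first charged, at 30 h
2. the remedy with the largest gain of target, or "none" below 2 percentage points (red / blue / ochre / none)
3. target present, in percent of the substrate first charged, after red
4. target present, in percent of the substrate first charged, after blue

Two views of this flask stand against each other. The forecast's author reads the steady fall of substrate as “with no slowing, so the enzyme stays alive” and forecasts target at 6 % now, 0.3 % after red and 0.1 % after blue, so the remedy is none.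

I read the same curve differently. The steady fall in the west run says that what works keeps working, not how much of the charge works. The impurity, at 0.89 µM against 1.0 µM of enzyme, would be the limiting reagent of the killing step. Over the last two readings target gained 1.2 percentage points while substrate lost 21 points, so I put target at 30 h near its last reading, which is more than the forecast's 6 %. From those readings I expect no gain of 2 points from red, and on red the forecast and I agree.

We part on blue. If the killing is over by 30 h, blue lifts the working enzyme to 1.11 µM, ten times the surplus. Ochre leaves the surplus where it was. So I commit to blue, with a gain above 2 points.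

The simulation gives 9.66 % now, 4.11 % after red and 14.8 % after blue. The gains are −5.6 points for red, 5.1 points for blue and −4 points for ochre, so the best remedy is blue. The forecast's expectation of a falling target holds in the untouched flask late in the run: at 30.0 h free target is made at 0.756 of the rate at which it is used up, each step taken net and going into its other forms counted as use, and red loses target.

    substrate + enzyme → target + enzyme, rate k1*[substrate]^2.5*[enzyme]/(1 + ([substrate]/Kh1)^2.5) (7.60 mM, k = 1.73 × 10⁵ /M².5/s)
    enzyme + impurity → spent catalyst (k = 12600 /M/s)
    substrate + target → side product (k = 0.274 /M/min)
    enzyme + target ⇌ idle complex (K = 74.0 /M, k = 6.02 /M/min)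

At 30.0 h the flask holds impurity 0 % of its own charge and, of the enzyme charge, spent catalyst 89.0 %, enzyme 10.3 % and idle complex 0.736 %; the last two make 11.0 %, beside a surplus share of 11.0 %. The neighbouring flask charges 1.7 × 10⁻⁶ M of enzyme with the same impurity. Its surplus is 0.810 µM, or 47.6 % of its enzyme charge. At 30.0 h it holds, of its enzyme charge, enzyme 39.5 % and idle complex 8.17 %, together 47.7 %, beside spent catalyst 52.4 %. Of its substrate charge, free substrate stands at 5.9 % and target, all its forms counted, at 27.9 %.

The data are simulated for substances that don't exist, noise included.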